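**Retrosynthetic overview**

- The target is the C8 tiglate of a tricyclic alcohol; the ester goes on last, and the C8 oxygen travels as a triisopropylsilyl ether.
- Key disconnection: the ring O–C10 bond and the C2=C3 bond of the 3(2H)-furanone are cut together, giving a monocyclic α,α'-dibromo ketone / N,N-dimethylamide.
- Enabling feature: in the furanone ring (O–C3=C2–C1(=O)–C10) the ring oxygen and C2 both sit on C3, and C10 and C2 flank the C1 ketone. The ring is thus an amide carbonyl (C3=O) joined to a 2-oxyallyl unit (C10–C1–C2). Because C3 and C10 are also the ends of the C4–C9 chain, making both bonds closes the furanone and the ten-membered carbocycle (C1–C10) at once.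
- The dibromo ketone comes from a methyl ketone (Wacker oxidation of a terminal alkene). C8 comes from CBS reduction of a ketone made by Negishi acylation of a lactone acid.
- The lactone acid (C6, C7, C11) comes from an Evans syn-aldol/lactonisation and a trans-methylation; C4 comes from an Evans allylation. Ring order: γ-lactone first (step 5), then furanone and ten-membered ring together (step 14).

Key step: step 14

Remark (chemistry): locants C1–C15 follow the germacrane skeleton of the target (C1 ring ketone, C2=C3 enol ether, C8 acyloxy carbon, C10 oxygen-bearing quaternary carbon, C12 lactone carbonyl). The side-chain stereocentre that becomes C10 is carried as an epimer mixture from 15 to 22, because step 14 makes it planar, so it has no stereo mark in those SMILES.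

**Route**

Step 1
Reactants: 1 (4R)-4-benzyl-3-propanoyl-1,3-oxazolidin-2-one; 2 3-iodoprop-1-ene (allyl iodide)
Product: 3 (4R)-4-benzyl-3-[(2S)-2-methylpent-4-enoyl]-1,3-oxazolidin-2-one
Conditions: NaN(SiMe3)2, THF, −78 °C; then 2, −78 to −40 °C
Reagents that add atoms: none
Why: Evans alkylation: the chelated Z-sodium enolate of the imide is allylated on the face away from the benzyl group, which sets C4 as S.

Step 2
Reactants: 3 (4R)-4-benzyl-3-[(2S)-2-methylpent-4-enoyl]-1,3-oxazolidin-2-one
Product: 4 (2S)-N,N,2-trimethylpent-4-enamide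
Conditions: AlMe3, Me2NH·HCl, CH2Cl2, 0 °C to rt; then 3, rt to 40 °C; aq. potassium sodium tartrate
Reagents that add atoms: dimethylamine hydrochloride, CNC.Cl
Why: Aminolysis of the imide by the aluminium amide made in the flask attacks the exocyclic carbonyl, gives the tertiary amide that the key step needs and frees the auxiliary without touching the alpha stereocentre.

Step 3
Reactants: 4 (2S)-N,N,2-trimethylpent-4-enamide
Product: 6 (2S)-N,N,2-trimethyl-4-oxobutanamide, via ozonide 5 (not isolated)
Conditions: O3, CH2Cl2, −78 °C; then PPh3, −78 °C to rt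
Reagents that add atoms: ozone, [O-][O+]=O
Why: Ozonolysis with reductive work-up cuts the terminal alkene to the aldehyde, and the stereocentre is safe because it is alpha to the amide and not to the new aldehyde.

Step 4
Reactants: 7 (4S)-4-benzyl-1,3-oxazolidin-2-one; 8 methyl 4-chloro-4-oxobutanoate
Product: 9 methyl 4-[(4S)-4-benzyl-2-oxo-1,3-oxazolidin-3-yl]-4-oxobutanoate
Conditions: n-BuLi, THF, −78 °C; then 8, −78 to 0 °C
Reagents that add atoms: none
Why: N-Acylation of the lithiated oxazolidinone by the acid chloride is faster than any attack on the methyl ester and sets up the auxiliary for the aldol step.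

Step 5
Reactants: 9 methyl 4-[(4S)-4-benzyl-2-oxo-1,3-oxazolidin-3-yl]-4-oxobutanoate; 6 (2S)-N,N,2-trimethyl-4-oxobutanamide
Product: 11 (4S)-4-benzyl-3-{[(2R,3S)-2-[(2S)-3-(dimethylamino)-2-methyl-3-oxopropyl]-5-oxooxolan-3-yl]carbonyl}-1,3-oxazolidin-2-one, via aldol adduct 10 (not isolated)
Conditions: Bu2BOTf, iPr2NEt, CH2Cl2, −78 to 0 °C; 6, −78 to 0 °C; pH 7 buffer, MeOH, H2O2; then PPTS (cat.), CH2Cl2, rt
Reagents that add atoms: none
Why: Evans syn-aldol reaction: the Z-boron enolate adds through a closed chair transition state under control of the (S)-auxiliary to set C7 (S) and C6 (R), and the new hydroxyl then closes the γ-lactone on the methyl ester (5-exo-trig), which is a better acyl donor than the tertiary amide, giving the trans-disubstituted ring.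

Step 6
Reactants: 11 the lactone imide from step 5
Product: 12 (2R,3S)-2-[(2S)-3-(dimethylamino)-2-methyl-3-oxopropyl]-5-oxooxolane-3-carboxylic acid
Conditions: LiOH, H2O2, THF/H2O, 0 °C; Na2SO3; then 1 M HCl to pH 2
Reagents that add atoms: hydrogen peroxide (as LiOOH), OO
Why: Hydroperoxide cleavage of the imide: LiOOH attacks the exocyclic N-acyl carbonyl selectively, and any lactone opened by hydroxide closes again on acidification.

Step 7
Reactants: 12 the lactone acid from step 6
Product: 13 (2R,3S,4S)-2-[(2S)-3-(dimethylamino)-2-methyl-3-oxopropyl]-4-methyl-5-oxooxolane-3-carboxylic acid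
Conditions: NaN(SiMe3)2 (2.3 equiv), THF, −78 °C; MeI, −78 to −40 °C; 1 M HCl
Reagents that add atoms: iodomethane, CI
Why: Alkylation of the carboxylate–lactone enolate dianion: MeI approaches C11 anti to the C7 carboxylate, which sets C11 (S) and the all-trans lactone, while the carboxylate keeps C7–H from being removed.

Step 8
Reactants: 14 2-methylbut-3-en-1-ol (racemic)
Product: 15 4-bromo-3-methylbut-1-ene
Conditions: CBr4, PPh3, CH2Cl2, 0 °C
Reagents that add atoms: tetrabromomethane, BrC(Br)(Br)Br
Why: Appel bromination converts the primary alcohol into the bromide under neutral conditions that leave the alkene alone.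

Step 9
Reactants: 13 the methylated lactone acid; 15 4-bromo-3-methylbut-1-ene
Product: 18 (2S)-N,N,2-trimethyl-3-[(2R,3S,4S)-4-methyl-3-(3-methylpent-4-enoyl)-5-oxooxolan-2-yl]propanamide, via acid chloride 16 (not isolated), via alkylzinc bromide 17 (not isolated)
Conditions: 13, 1-chloro-N,N,2-trimethylprop-1-en-1-amine, CH2Cl2, 0 °C; 15, Zn, LiCl, THF, 40 °C; then combine, Pd(PPh3)4 (5 mol %), THF, 0 °C to rt
Reagents that add atoms: 1-chloro-N,N,2-trimethylprop-1-en-1-amine, CC(C)=C(Cl)N(C)C (chlorine of 16 only); zinc, [Zn] (zinc of 17 only)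
Why: Negishi acylation: the acid chloride is made under neutral conditions that spare the tertiary amide, and Pd(PPh3)4 (zerovalent palladium) couples it with the alkylzinc bromide to the ketone without over-addition and without touching lactone or amide.

Step 10
Reactants: 18 the C8 ketone
Product: 19 (2S)-3-[(2R,3R,4S)-3-[(1S)-1-hydroxy-3-methylpent-4-en-1-yl]-4-methyl-5-oxooxolan-2-yl]-N,N,2-trimethylpropanamide
Conditions: (R)-2-methyl-CBS-oxazaborolidine (20 mol %), catecholborane, toluene, −78 °C; MeOH, aq. NaHCO3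
Reagents that add atoms: none
Why: Corey–Bakshi–Shibata reduction: the (R)-oxazaborolidine directs hydride to the Re face of the C8 ketone by telling the branched ring carbon C7 from the CH2 side, which sets C8 (S), and catecholborane at low temperature leaves alkene, lactone and amide alone.

Step 11
Reactants: 19 the C8 alcohol
Product: 20 (2S)-N,N,2-trimethyl-3-[(2R,3S,4S)-4-methyl-3-[(1S)-3-methyl-1-(triisopropylsilyloxy)pent-4-en-1-yl]-5-oxooxolan-2-yl]propanamide
Conditions: TIPSOTf, 2,6-lutidine, CH2Cl2, −20 to 0 °C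
Reagents that add atoms: triisopropylsilyl trifluoromethanesulfonate, CC(C)[Si](OS(=O)(=O)C(F)(F)F)(C(C)C)C(C)C
Why: Silyl triflate silylation of the secondary alcohol under non-nucleophilic conditions, before the free γ-hydroxyl can translactonise onto C12; the triisopropylsilyl ether resists the HBr of step 13 and cannot act as a neighbouring group in step 14.

Step 12
Reactants: 20 the silyl ether alkene
Product: 21 (2S)-N,N,2-trimethyl-3-[(2R,3S,4S)-4-methyl-3-[(1S)-3-methyl-4-oxo-1-(triisopropylsilyloxy)pentyl]-5-oxooxolan-2-yl]propanamide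
Conditions: PdCl2 (10 mol %), CuCl, O2 (1 atm), DMF/H2O 7:1, rt
Reagents that add atoms: water, O
Why: Tsuji–Wacker oxidation: Markovnikov hydroxypalladation of the monosubstituted alkene gives the methyl ketone, with water as the oxygen source and O2 as the terminal oxidant.

Step 13
Reactants: 21 the methyl ketone
Product: 22 (2S)-3-[(2R,3S,4S)-3-[(1S)-3,5-dibromo-3-methyl-4-oxo-1-(triisopropylsilyloxy)pentyl]-4-methyl-5-oxooxolan-2-yl]-N,N,2-trimethylpropanamide
Conditions: Br2 (2.05 equiv), HBr/AcOH (5 mol %), CH2Cl2, 0 °C, dark; aq. NaHCO3/Na2S2O3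
Reagents that add atoms: bromine, BrBr
Why: Acid-catalysed α-bromination of the ketone through its enols: the first bromine enters at the tertiary C10 (more substituted enol), the second can then only enter at the methyl carbon C2, and amide and lactone do not enolise under these conditions.

Step 14
Reactants: 22 the α,α'-dibromo ketone amide
Product: 24 (4S,6R,7S,8S,10R,11S)-3,10-epoxy-1-oxo-8-(triisopropylsilyloxy)germacr-2-en-12,6-olide, via C3 aminal 23 (not isolated)
Conditions: Fe2(CO)9 (1.5 equiv), benzene, 45 °C, slow addition of 22 (final about 2 mM), Ar; then SiO2, EtOAc, rt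
Reagents that add atoms: none
Why: Proposed new method: Fe2(CO)9 (zerovalent iron) reduces the α,α'-dibromo ketone to an iron-bound 2-oxyallyl cation spanning C10–C1–C2; the tethered amide oxygen adds to its tertiary terminus C10 (nine-membered O-alkyl imidate ring, 9-exo attack on the trigonal cation terminus) and the enolate carbon C2 then adds across that ring to the iminium carbon C3 (formally 5-(enolendo)-exo-trig for the furanone and 10-exo-trig for the carbocycle, the second bond of a stepwise [3+2] annulation), so that one transannular bond closes the furanone and the ten-membered ring together, after which aminal 23 loses dimethylamine toward C2 to give the conjugated C2=C3 enol ether. The closest known reaction is the intermolecular iron-carbonyl-promoted [3+2] cyclocoupling of α,α'-dibromo ketones with N,N-dimethylcarboxamides to 3(2H)-furanones, which shows the same regiochemistry (amide oxygen to the more substituted terminus, carbon–carbon bond at the less substituted one); what is new is the intramolecular version through a medium ring. C10 is the only new stereocentre: the planar oxyallyl can offer either face by rotation about C9–C10, and the rotamer that keeps the bulky iron-enolate arm (C1–C2) anti to the C8 triisopropylsilyloxy group and leaves the small methyl group syn to it is expected to cyclise, which gives 10R; since O-alkylation of the amide next to an enolate is reversible, the ratio should in the end reflect the strain of the two bridged transition states for the C2–C3 closure. The step needs cyclisation to beat oligomerisation and proton loss from the cation (slow addition, high dilution), capture by the amide rather than by the lactone carbonyl (only the amide oxygen is nucleophilic enough, and the silyl ether cannot act as a neighbouring group), and elimination toward C2 rather than C4 (C2–H is alpha to the C1 ketone and gives the conjugated product). C4, alpha to the transient iminium carbon, should keep its configuration because the medium contains no base until dimethylamine is released.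

Step 15
Reactants: 24 the tricyclic silyl ether
Product: 25 (4S,6R,7R,8S,10R,11S)-8-hydroxy-3,10-epoxy-1-oxogermacr-2-en-12,6-olide (C7 unchanged in space; its descriptor changes by priority only)
Conditions: HF·pyridine, pyridine, THF, 0 °C to rt
Reagents that add atoms: none
Why: Fluoride-mediated cleavage of the silyl ether; the vinylogous ester and the lactone are stable to buffered HF·pyridine.

Step 16
Reactants: 25 the tricyclic C8 alcohol; 26 (2E)-2-methylbut-2-enoyl chloride (tigloyl chloride)
Product: 27 (4S,6R,7S,8S,10R,11S)-3,10-epoxy-1-oxo-8-[(2E)-2-methylbut-2-enoyloxy]germacr-2-en-12,6-olide (CNP0235937.1)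
Conditions: DMAP (0.2 equiv), Et3N, CH2Cl2, 0 °C to rt
Reagents that add atoms: none
Why: DMAP-catalysed acylation of the secondary alcohol by the acid chloride; the tiglate is the stable E isomer and no base-sensitive stereocentre is exposed.

**Compound list**

1 | (4R)-4-benzyl-3-propanoyl-1,3-oxazolidin-2-one | CCC(=O)N1[C@H](Cc2ccccc2)COC1=O | starting material
2 | 3-iodoprop-1-ene (allyl iodide) | C=CCI | starting material
3 | (4R)-4-benzyl-3-[(2S)-2-methylpent-4-enoyl]-1,3-oxazolidin-2-one | C=CC[C@H](C)C(=O)N1[C@H](Cc2ccccc2)COC1=O | intermediate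
4 | (2S)-N,N,2-trimethylpent-4-enamide | C=CC[C@H](C)C(=O)N(C)C | intermediate
5 | (2S)-N,N,2-trimethyl-3-(1,2,4-trioxolan-3-yl)propanamide (ozonide, not isolated) | CN(C)C(=O)[C@@H](C)CC1OCOO1 | intermediate
6 | (2S)-N,N,2-trimethyl-4-oxobutanamide | CN(C)C(=O)[C@@H](C)CC=O | intermediate
7 | (4S)-4-benzyl-1,3-oxazolidin-2-one | O=C1N[C@@H](Cc2ccccc2)CO1 | starting material
8 | methyl 4-chloro-4-oxobutanoate | COC(=O)CCC(Cl)=O | starting material
9 | methyl 4-[(4S)-4-benzyl-2-oxo-1,3-oxazolidin-3-yl]-4-oxobutanoate | COC(=O)CCC(=O)N1[C@@H](Cc2ccccc2)COC1=O | intermediate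
10 | methyl (3S,4R,6S)-3-{[(4S)-4-benzyl-2-oxo-1,3-oxazolidin-3-yl]carbonyl}-7-(dimethylamino)-4-hydroxy-6-methyl-7-oxoheptanoate (aldol adduct, not isolated) | CN(C)C(=O)[C@@H](C)C[C@@H](O)[C@H](CC(=O)OC)C(=O)N1[C@@H](Cc2ccccc2)COC1=O | intermediate
11 | (4S)-4-benzyl-3-{[(2R,3S)-2-[(2S)-3-(dimethylamino)-2-methyl-3-oxopropyl]-5-oxooxolan-3-yl]carbonyl}-1,3-oxazolidin-2-one | CN(C)C(=O)[C@@H](C)C[C@H]1OC(=O)C[C@@H]1C(=O)N1[C@@H](Cc2ccccc2)COC1=O | intermediate
12 | (2R,3S)-2-[(2S)-3-(dimethylamino)-2-methyl-3-oxopropyl]-5-oxooxolane-3-carboxylic acid | CN(C)C(=O)[C@@H](C)C[C@H]1OC(=O)C[C@@H]1C(=O)O | intermediate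
13 | (2R,3S,4S)-2-[(2S)-3-(dimethylamino)-2-methyl-3-oxopropyl]-4-methyl-5-oxooxolane-3-carboxylic acid | CN(C)C(=O)[C@@H](C)C[C@H]1OC(=O)[C@@H](C)[C@@H]1C(=O)O | intermediate
14 | 2-methylbut-3-en-1-ol (racemic) | C=CC(C)CO | starting material
15 | 4-bromo-3-methylbut-1-ene | C=CC(C)CBr | intermediate
16 | (2R,3S,4S)-2-[(2S)-3-(dimethylamino)-2-methyl-3-oxopropyl]-4-methyl-5-oxooxolane-3-carbonyl chloride (not isolated) | CN(C)C(=O)[C@@H](C)C[C@H]1OC(=O)[C@@H](C)[C@@H]1C(Cl)=O | intermediate
17 | bromo(2-methylbut-3-en-1-yl)zinc (not isolated) | C=CC(C)C[Zn]Br | intermediate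
18 | (2S)-N,N,2-trimethyl-3-[(2R,3S,4S)-4-methyl-3-(3-methylpent-4-enoyl)-5-oxooxolan-2-yl]propanamide | CN(C)C(=O)[C@@H](C)C[C@H]1OC(=O)[C@@H](C)[C@@H]1C(=O)CC(C)C=C | intermediate
19 | (2S)-3-[(2R,3R,4S)-3-[(1S)-1-hydroxy-3-methylpent-4-en-1-yl]-4-methyl-5-oxooxolan-2-yl]-N,N,2-trimethylpropanamide | CN(C)C(=O)[C@@H](C)C[C@H]1OC(=O)[C@@H](C)[C@@H]1[C@@H](O)CC(C)C=C | intermediate
20 | (2S)-N,N,2-trimethyl-3-[(2R,3S,4S)-4-methyl-3-[(1S)-3-methyl-1-(triisopropylsilyloxy)pent-4-en-1-yl]-5-oxooxolan-2-yl]propanamide | CN(C)C(=O)[C@@H](C)C[C@H]1OC(=O)[C@@H](C)[C@@H]1[C@@H](O[Si](C(C)C)(C(C)C)C(C)C)CC(C)C=C | intermediate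
21 | (2S)-N,N,2-trimethyl-3-[(2R,3S,4S)-4-methyl-3-[(1S)-3-methyl-4-oxo-1-(triisopropylsilyloxy)pentyl]-5-oxooxolan-2-yl]propanamide | CN(C)C(=O)[C@@H](C)C[C@H]1OC(=O)[C@@H](C)[C@@H]1[C@@H](O[Si](C(C)C)(C(C)C)C(C)C)CC(C)C(C)=O | intermediate
22 | (2S)-3-[(2R,3S,4S)-3-[(1S)-3,5-dibromo-3-methyl-4-oxo-1-(triisopropylsilyloxy)pentyl]-4-methyl-5-oxooxolan-2-yl]-N,N,2-trimethylpropanamide | CN(C)C(=O)[C@@H](C)C[C@H]1OC(=O)[C@@H](C)[C@@H]1[C@@H](O[Si](C(C)C)(C(C)C)C(C)C)CC(C)(Br)C(=O)CBr | intermediate
23 | (4S,6R,7S,8S,10R,11S)-3-(dimethylamino)-3,10-epoxy-1-oxo-8-(triisopropylsilyloxy)germacran-12,6-olide (C3 aminal, C3 epimers, not isolated) | CC(C)[Si](C(C)C)(C(C)C)O[C@H]1C[C@@]2(C)OC(N(C)C)(CC2=O)[C@@H](C)C[C@H]2OC(=O)[C@@H](C)[C@H]12 | intermediate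
24 | (4S,6R,7S,8S,10R,11S)-3,10-epoxy-1-oxo-8-(triisopropylsilyloxy)germacr-2-en-12,6-olide | CC(C)[Si](C(C)C)(C(C)C)O[C@H]1C[C@@]2(C)OC(=CC2=O)[C@@H](C)C[C@H]2OC(=O)[C@@H](C)[C@H]12 | intermediate
25 | (4S,6R,7R,8S,10R,11S)-8-hydroxy-3,10-epoxy-1-oxogermacr-2-en-12,6-olide | O[C@H]1C[C@@]2(C)OC(=CC2=O)[C@@H](C)C[C@H]2OC(=O)[C@@H](C)[C@H]12 | intermediate
26 | (2E)-2-methylbut-2-enoyl chloride (tigloyl chloride) | C/C=C(\C)C(Cl)=O | starting material
27 | (4S,6R,7S,8S,10R,11S)-3,10-epoxy-1-oxo-8-[(2E)-2-methylbut-2-enoyloxy]germacr-2-en-12,6-olide (CNP0235937.1) | C/C=C(\C)C(=O)O[C@H]1C[C@@]2(C)OC(=CC2=O)[C@@H](C)C[C@H]2OC(=O)[C@@H](C)[C@H]12 | target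

**Step count and risks**

Total steps: 16. Longest linear sequence: 14 (steps 1–3, 5–7, 9–16); steps 4 and 8 are side branches.

Steps most likely to fail:

1. Step 14 (proposed new method). Capture of the oxyallyl cation by the tethered amide has to pass through a nine-membered transition state and may be too slow. Proton loss to the enone, reduction to the parent ketone or intermolecular capture could then win. The amide may also add to the other face of C10. Fallback, known chemistry only, sets out from 13 and returns at 25; it takes the ring closure out of the annulation.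
   - Acid 13 is turned into the S-ethyl thioester F1 (EtSH, EDC, DMAP).
   - The amide of F1 is annulated with 1,3-dibromobutan-2-one and Fe2(CO)9 in the documented intermolecular manner. This still makes both furanone bonds in one operation and gives the 2-methyl-3(2H)-furanone F2 (C10–H, epimer mixture).
   - Liebeskind–Srogl-type coupling of the thioester with tributyl(vinyl)stannane (Pd2(dba)3, tri(2-furyl)phosphine, CuO2PPh2) gives the vinyl ketone F3.
   - Cs2CO3 in MeCN at high dilution closes the ten-membered ring by intramolecular Michael addition of the furanone enolate (C10) to the enone (new C9–C10 bond), giving the diketone F4. The addition is reversible, so C10 settles under thermodynamic control.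
   - Reduction of the C8 ketone of F4 (CBS catalyst with catecholborane, or NaBH4; the vinylogous ester carbonyl C1 is much less electrophilic) gives 25.

2. Step 10. Facial selectivity may be poor: the catalyst has to tell the ring carbon C7 from a β-branched CH2 group and may be overridden by the bias of the lactone. Fallback, sets out from 18 and returns at 19: hydride is delivered under substrate control instead (LiBH(s-Bu)3, THF, −78 °C). If this gives the (8R)-alcohol F5, the centre is inverted by Mitsunobu esterification with chloroacetic acid (PPh3, DIAD) to the (8S)-chloroacetate F6. Thiourea/NaHCO3 in EtOH then removes the chloroacetyl group to give 19.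

3. Step 13. Regiocontrol may be lost (a second bromine entering the already brominated methyl carbon, or polybromination), and the HBr formed may cleave the silyl ether. Fallback, sets out from 20 and returns at 22, bypassing 21: NBS in THF/H2O converts the alkene into the bromohydrin F7 (bromine on the terminal carbon). Dess–Martin oxidation gives the bromomethyl ketone F8. A single acid-catalysed bromination (Br2, 1 equiv) then enters only at the tertiary C10, which halves the HBr load and removes the regiochemical question at C2.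

**Further compounds**

F1 | step 14 | S-ethyl (2R,3S,4S)-2-[(2S)-3-(dimethylamino)-2-methyl-3-oxopropyl]-4-methyl-5-oxooxolane-3-carbothioate | CN(C)C(=O)[C@@H](C)C[C@H]1OC(=O)[C@@H](C)[C@@H]1C(=O)SCC
F2 | step 14 | S-ethyl (2R,3S,4S)-4-methyl-2-[(2S)-2-(5-methyl-4-oxo-4,5-dihydrofuran-2-yl)propyl]-5-oxooxolane-3-carbothioate | CC1OC(=CC1=O)[C@@H](C)C[C@H]1OC(=O)[C@@H](C)[C@@H]1C(=O)SCC
F3 | step 14 | (3S,4S,5R)-4-acryloyl-3-methyl-5-[(2S)-2-(5-methyl-4-oxo-4,5-dihydrofuran-2-yl)propyl]oxolan-2-one | CC1OC(=CC1=O)[C@@H](C)C[C@H]1OC(=O)[C@@H](C)[C@@H]1C(=O)C=C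
F4 | step 14 | (4S,6R,7S,10R,11S)-3,10-epoxy-1,8-dioxogermacr-2-en-12,6-olide | O=C1C[C@@]2(C)OC(=CC2=O)[C@@H](C)C[C@H]2OC(=O)[C@@H](C)[C@H]12
F5 | step 10 | (2S)-3-[(2R,3R,4S)-3-[(1R)-1-hydroxy-3-methylpent-4-en-1-yl]-4-methyl-5-oxooxolan-2-yl]-N,N,2-trimethylpropanamide | CN(C)C(=O)[C@@H](C)C[C@H]1OC(=O)[C@@H](C)[C@@H]1[C@H](O)CC(C)C=C
F6 | step 10 | (1S)-1-[(2R,3S,4S)-2-[(2S)-3-(dimethylamino)-2-methyl-3-oxopropyl]-4-methyl-5-oxooxolan-3-yl]-3-methylpent-4-en-1-yl chloroacetate | CN(C)C(=O)[C@@H](C)C[C@H]1OC(=O)[C@@H](C)[C@@H]1[C@@H](OC(=O)CCl)CC(C)C=C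
F7 | step 13 | (2S)-3-[(2R,3S,4S)-3-[(1S)-5-bromo-4-hydroxy-3-methyl-1-(triisopropylsilyloxy)pentyl]-4-methyl-5-oxooxolan-2-yl]-N,N,2-trimethylpropanamide | CN(C)C(=O)[C@@H](C)C[C@H]1OC(=O)[C@@H](C)[C@@H]1[C@@H](O[Si](C(C)C)(C(C)C)C(C)C)CC(C)C(O)CBr
F8 | step 13 | (2S)-3-[(2R,3S,4S)-3-[(1S)-5-bromo-3-methyl-4-oxo-1-(triisopropylsilyloxy)pentyl]-4-methyl-5-oxooxolan-2-yl]-N,N,2-trimethylpropanamide | CN(C)C(=O)[C@@H](C)C[C@H]1OC(=O)[C@@H](C)[C@@H]1[C@@H](O[Si](C(C)C)(C(C)C)C(C)C)CC(C)C(=O)CBr
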